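Time spent warm was what I followed in these flasks: in Friday's run target stood near its level at the first reading, and the isomer of the product crept up afterwards.

| flask | starting material | coupling partner | second substrate | temperature | remark | time |
|---|---|---|---|---|---|---|
| Monday's | 0.15 M | 0.80 equiv | 1 equiv | 5 °C | run made earlier |  |
| Wednesday's | 0.15 M | 0.54 equiv | 1 equiv | 20 °C | run made earlier |  |
| Friday's | 0.15 M | 1.2 equiv | 1 equiv | 5 °C | run made earlier |  |
| Thursday's | 0.075 M | 0.80 equiv | 1 equiv | 20 °C | run made earlier |  |
| south-west | 0.15 M | 0.800 equiv (fed, over 2.5 h) | 1.00 equiv | 20 °C | all else is in the flask from the start; the feed brings no volume worth counting | 3.0 h |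
| east | 0.15 M | 0.800 equiv | 1.00 equiv | 20 °C | everything together at the start | 3.0 h |
| north-west | 0.15 M (fed, over 2.5 h) | 0.800 equiv | 1.00 equiv | 20 °C | all else is in the flask from the start; the feed brings no volume worth counting | 3.0 h |
| west | 0.15 M (fed, over 2.5 h) | 0.800 equiv | 1.00 equiv |  | the addition at −20 °C, then warmed to 20 °C; the feed brings no volume worth counting | 3.0 h |

| run | time / h | target / % | isomer of the product / % |
|---|---|---|---|
| Monday's | 0.500 | 21.4 | 3.0 |
| Monday's | 1.00 | 23.4 | 0 |
| Monday's | 2.00 | 21.1 | 2.0 |
| Monday's | 3.00 | 21.8 | 4.1 |
| Monday's | 4.00 | 21.9 | 3.5 |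
| Wednesday's | 0.200 | 17.9 | 0 |
| Wednesday's | 0.333 | 15.9 | 4.0 |
| Wednesday's | 0.417 | 16.9 | 3.9 |
| Wednesday's | 0.667 | 17.9 | 3.9 |
| Wednesday's | 1.00 | 15.0 | 5.3 |
| Wednesday's | 1.50 | 15.7 | 5.3 |
| Wednesday's | 2.50 | 17.7 | 7.0 |
| Friday's | 0.250 | 35.4 | 0 |
| Friday's | 0.667 | 35.8 | 1.7 |
| Friday's | 1.33 | 33.4 | 2.3 |
| Friday's | 2.00 | 32.5 | 3.0 |
| Friday's | 3.00 | 32.7 | 6.3 |
| Friday's | 4.00 | 30.2 | 7.3 |
| Friday's | 5.00 | 32.6 | 7.8 |
| Thursday's | 0.500 | 20.5 | 4.6 |
| Thursday's | 1.00 | 18.9 | 4.3 |
| Thursday's | 1.33 | 19.4 | 6.4 |
| Thursday's | 2.00 | 20.0 | 7.8 |
| Thursday's | 2.50 | 19.5 | 5.6 |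

(scatter of a reading: 1 percentage point)

- what was read earlier has a scatter of 1 percentage point, one standard deviation

- which flask leads in share of target in target plus isomer of the product ("all alike" within 1.5 percentage points) (south-west / east / north-west / west / all alike)
- share of target in target plus isomer of the product at the end, south-west
- share of target in target plus isomer of the product at the end, east
- share of target in target plus isomer of the product at the end, north-west
- share of target in target plus isomer of the product at the end, west

I solved the two ends first. At the old end, target that has stood long at 20 °C holds a steady share; the late readings of Wednesday's and Thursday's, pooled, gave 74.2 %, which I took as thermodynamic control. At the young end, I took target just born to be still pure, which is kinetic control. I joined them with an exponential in the age of the target: the share is the old-end share, plus the remaining gap times the mean of e to the power of minus age over the relaxation time. Thursday's isomer share of 18.3 % at 0.500 h put that time at 0.405 h, a figure from one reading that carries its scatter.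

East's target is born at the start and 3.0 h is long against that time, so east lies at the old end, 74.2 %. In south-west and north-west target is born steadily during the feed, so its age runs from 0.500 h to 3.0 h, and the mean gave 75.4 %. The readings pointed to slower ageing in the cold: Friday's at 5 °C needed 3.00 h for an isomer share of 16.2 %, while Thursday's at 20 °C showed 18.3 % at 0.500 h, though the charges of these runs differ too. So I counted no ageing in west's feed at −20 °C. If west's target is all born at the warming, it ages 0.500 h, which gives 81.7 %. Target born later is younger, so I placed west a little above that and ahead of the others.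

The forecast, which differs from my reckoning for west and east, gave south-west 76 %, east 71 %, north-west 76 % and west 92 %, with west leading, and warned: “The risk is that coupling stalls until warming”.

The flasks gave south-west 75.2 %, east 73.1 %, north-west 74.9 % and west 83.7 %, so west led.

    target ⇌ isomer of the product (K = 0.370, k = 0.00910 /min, Ea = 92.0 kJ/mol, ΔH = −2.00 kJ/mol)
    second substrate + coupling partner ⇌ second product (K = 13.0 /M, k = 24.0 /M/min, Ea = 63.0 kJ/mol, ΔH = −47.0 kJ/mol)
    starting material + coupling partner ⇌ target (K = 11.0 /M, k = 3.20 /M/min, Ea = 39.0 kJ/mol, ΔH = −13.0 kJ/mol)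
    (constants at 20 °C)

A neighbour of west was charged with 2.00 equiv of coupling partner, with the other charges and the time held. My relaxation time of 0.405 h holds no charge, and the age after warming stays 0.500 h, so the same reckoning gives 81.7 % again. This neighbour held more target than west, 50.6 % against 24.6 %, and its share was 83.2 %.

Readings and results come from a simulation with constants of no real substance; the scatter is artificial.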